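**Strategy.** The isoflavanone is disconnected at two bonds on neighbouring carbons of ring C: C3–C1' (to ring B) and C4–O. Both carbons are the alkene carbons of a 2H-chromene fused to ring A, and C4 is benzylic to the 5,7-dioxygenated ring A, which steers palladium to C4 and opens it to attack by water. One enantioselective oxidative Heck oxyarylation therefore joins the ring B boronic acid to C3, hydroxylates C4 and sets the C3 stereocentre. Its precursors are 5-silyloxy-7-methoxy-2H-chromene and (7-methoxy-2,2-dimethyl-2H-chromen-6-yl)boronic acid; oxidation of C4–OH and desilylation complete the route.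

Key step: step 10

Ring labels: ring A is the benzene ring of the chromanone, ring C its pyranone ring, ring B the benzene ring attached at C3, and ring D the dimethylpyran fused to ring B.

Stereochemical check: the target is (3S); the alcohol from the key step is trans-(3S,4R), and only C3 survives to the target.

Ligand choice: the alkene face that the pyridine-oxazoline ligand selects on a cis-disubstituted cyclic styrene cannot be predicted with certainty. The route is written with whichever enantiomer of t-BuPyOx delivers the (3S) series.

Design remarks on the access to chromene 9: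
- The TBS ether is kept because fluoride removes it under non-basic conditions that spare the enolisable C3 centre.
- A borohydride reduction in methanol would expose the ortho-acyl aryl silyl ether to alkoxide (silyl loss or transfer to the C4 alkoxide), so the ketone is reduced with i-Bu2AlH in an aprotic solvent at −78 °C.
- An acid-catalysed dehydration would endanger the silyl ether and the electron-rich chromene, so water is removed through the mesylate under basic conditions.

**Route**

Step 1
Reactants: 1 phloroglucinol; 2 3-chloropropanoic acid
Product: 3 3-chloro-1-(2,4,6-trihydroxyphenyl)propan-1-one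
Conditions: CF3SO3H, 80 °C
Reagents that add atoms: none
Why: Friedel–Crafts acylation of the strongly activated arene by the acylium species formed from the acid in CF3SO3H gives one product because the three free ring positions are equivalent.

Step 2
Reactants: 3 3-chloro-1-(2,4,6-trihydroxyphenyl)propan-1-one
Product: 4 5,7-dihydroxychroman-4-one
Conditions: 2 M NaOH (aq), 0 °C to rt; then HCl to pH 2
Reagents that add atoms: none
Why: Intramolecular Williamson etherification (6-exo-tet displacement of chloride by an ortho phenoxide) closes ring C, and either ortho phenoxide leads to the same chromanone.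

Step 3
Reactants: 4 5,7-dihydroxychroman-4-one
Product: 5 5-hydroxy-7-methoxychroman-4-one
Conditions: MeI (1.1 equiv), K2CO3, acetone, 40 °C
Reagents that add atoms: iodomethane, CI
Why: Williamson methylation is selective for the 7-OH, which is the more acidic and free phenol, whereas the 5-OH is held in a hydrogen bond to the C4 carbonyl.

Step 4
Reactants: 5 5-hydroxy-7-methoxychroman-4-one
Product: 6 5-(tert-butyldimethylsilyloxy)-7-methoxychroman-4-one
Conditions: TBSCl, imidazole, DMF, rt to 40 °C
Reagents that add atoms: tert-butyldimethylsilyl chloride, CC(C)(C)[Si](C)(C)Cl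
Why: Imidazole-promoted O-silylation caps the remaining chelated phenol under mild basic conditions that do not enolise or open the chromanone.

Step 5
Reactants: 6 5-(tert-butyldimethylsilyloxy)-7-methoxychroman-4-one
Product: 7 racemic 5-(tert-butyldimethylsilyloxy)-7-methoxychroman-4-ol
Conditions: i-Bu2AlH, CH2Cl2, −78 °C; aq. potassium sodium tartrate
Reagents that add atoms: none
Why: Hydride reduction of the ketone by i-Bu2AlH at −78 °C gives an aluminium alkoxide that should not take over the neighbouring silyl group; the new C4 centre is racemic and is removed in step 6.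

Step 6
Reactants: 7 racemic 5-(tert-butyldimethylsilyloxy)-7-methoxychroman-4-ol
Product: 9 5-(tert-butyldimethylsilyloxy)-7-methoxy-2H-chromene, via C4 mesylate 8 (not isolated)
Conditions: MsCl, Et3N, CH2Cl2, 0 °C to rt
Reagents that add atoms: none
Why: Mesylation followed by E1-type loss of methanesulfonate from the donor-stabilised benzylic carbon and removal of a C3 proton by Et3N dehydrates the alcohol without acid, so the aryl silyl ether and the enol-ether-like alkene should survive.

Step 7
Reactants: 10 4-bromo-3-methoxyphenol; 11 3-chloro-3-methylbut-1-yne
Product: 12 1-bromo-2-methoxy-4-[(2-methylbut-3-yn-2-yl)oxy]benzene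
Conditions: DBU, CuCl2 (cat.), MeCN, 0 °C
Reagents that add atoms: none
Why: Copper-catalysed O-propargylation of the phenoxide by the tertiary propargylic chloride, through a copper acetylide that ionises readily, is the standard entry to aryl 1,1-dimethylpropargyl ethers and leaves the aryl bromide untouched.

Step 8
Reactants: 12 1-bromo-2-methoxy-4-[(2-methylbut-3-yn-2-yl)oxy]benzene
Product: 15 6-bromo-7-methoxy-2,2-dimethyl-2H-chromene, via ortho-allenylphenol 13 (not isolated), via ortho-quinone methide 14 (not isolated)
Conditions: PhNEt2, 190 °C
Reagents that add atoms: none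
Why: Aromatic propargyl Claisen rearrangement to the free ortho carbon para to the methoxy group, then tautomerisation, 1,5-hydrogen shift and oxa-6π electrocyclisation, builds ring D; migration to the carbon between the two oxygen substituents should be disfavoured because the bromine pushes the methoxy group towards that site and a meta donor directs to the carbon para to it.

Step 9
Reactants: 15 6-bromo-7-methoxy-2,2-dimethyl-2H-chromene
Product: 18 (7-methoxy-2,2-dimethyl-2H-chromen-6-yl)boronic acid, via aryllithium 16 (not isolated), via lithium aryltrimethoxyborate 17 (not isolated)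
Conditions: n-BuLi, THF, −78 °C; B(OMe)3, −78 °C to rt; 1 M HCl to pH 5, 0 °C
Reagents that add atoms: trimethyl borate, COB(OC)OC; water, O
Why: Bromine–lithium exchange at −78 °C is much faster than any attack of n-BuLi on the chromene, and borylation of the ortho-methoxy-stabilised aryllithium followed by mild hydrolysis gives the boronic acid.

Step 10
Reactants: 9 5-(tert-butyldimethylsilyloxy)-7-methoxy-2H-chromene; 18 (7-methoxy-2,2-dimethyl-2H-chromen-6-yl)boronic acid (1.5 equiv, added in portions)
Product: 19 (3S,4R)-trans-5-(tert-butyldimethylsilyloxy)-7-methoxy-3-(7-methoxy-2,2-dimethyl-2H-chromen-6-yl)chroman-4-ol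
Conditions: Pd(OCOCF3)2 (10 mol %), t-BuPyOx (12 mol %, the enantiomer that furnishes the 3S alcohol), 1,4-benzoquinone (1.5 equiv), H2O (10 equiv), acetone, 30 °C; filtration through Et3N-washed silica
Reagents that add atoms: water, O
Why: Proposed new method: boronic acid 18 should transmetalate to the cationic t-BuPyOx complex of divalent palladium, and the resulting aryl–palladium species should bind the C3=C4 alkene of 9 and insert it syn, the aryl group migrating to C3 and the metal ending on C4 as a π-benzyl complex supported by the electron-rich ring A. The hydrogen left on C3 then lies on the face opposite the metal, so no syn β-hydrogen is available for elimination; water instead attacks C4 from the face away from palladium, and the zerovalent palladium released is reoxidised by 1,4-benzoquinone. The closest known reaction types are the enantioselective oxidative Heck arylation of alkenes by arylboronic acids with pyridine-oxazoline palladium catalysts and the Heck oxyarylation of 2H-chromenes by ortho-halophenols, which places carbon on C3 and oxygen on C4 in the same way but with a tethered phenol. No ring is closed in this step. C3 is set by the ligand, which decides the alkene face that inserts, and C4 follows from C3 as trans through syn carbopalladation and anti hydroxylation (its configuration is erased in step 11, so either C4 epimer would serve). The step needs regioselectivity, secured by the styrene-like polarisation of 9 and the benzylic stabilisation of palladium on C4, and chemoselectivity over the ring D alkene of 18 and 19, secured by the fully substituted C2 carbon next to it, which blocks delivery of an aryl group to the adjacent alkene carbon.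

Step 11
Reactants: 19 (3S,4R)-trans-5-(tert-butyldimethylsilyloxy)-7-methoxy-3-(7-methoxy-2,2-dimethyl-2H-chromen-6-yl)chroman-4-ol
Product: 20 (3S)-5-(tert-butyldimethylsilyloxy)-7-methoxy-3-(7-methoxy-2,2-dimethyl-2H-chromen-6-yl)chroman-4-one
Conditions: Dess–Martin periodinane, NaHCO3, CH2Cl2, 0 °C to rt
Reagents that add atoms: none
Why: Dess–Martin oxidation of the secondary benzylic alcohol under bicarbonate buffering is neither acidic enough to ionise C4 nor basic enough to enolise the new ketone, so the C3 configuration should be carried over while the C4 centre is erased.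

Step 12
Reactants: 20 (3S)-5-(tert-butyldimethylsilyloxy)-7-methoxy-3-(7-methoxy-2,2-dimethyl-2H-chromen-6-yl)chroman-4-one
Product: 21 (3S)-5-hydroxy-7-methoxy-3-(7-methoxy-2,2-dimethyl-2H-chromen-6-yl)chroman-4-one
Conditions: HF·pyridine, THF, 0 °C; aq. NaH2PO4/Na2HPO4 buffer (pH 7)
Reagents that add atoms: none
Why: Fluoride-driven desilylation of the aryl silyl ether, activated as a vinylogous silyl ester by the peri carbonyl group, should be fast under these non-basic conditions, which do not epimerise C3 or touch the ring D alkene.

**Compound list**

1 | phloroglucinol | Oc1cc(O)cc(O)c1 | starting material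
2 | 3-chloropropanoic acid | OC(=O)CCCl | starting material
3 | 3-chloro-1-(2,4,6-trihydroxyphenyl)propan-1-one | O=C(CCCl)c1c(O)cc(O)cc1O | intermediate
4 | 5,7-dihydroxychroman-4-one | O=C1CCOc2cc(O)cc(O)c12 | intermediate
5 | 5-hydroxy-7-methoxychroman-4-one | COc1cc(O)c2C(=O)CCOc2c1 | intermediate
6 | 5-(tert-butyldimethylsilyloxy)-7-methoxychroman-4-one | COc1cc(O[Si](C)(C)C(C)(C)C)c2C(=O)CCOc2c1 | intermediate
7 | racemic 5-(tert-butyldimethylsilyloxy)-7-methoxychroman-4-ol | COc1cc(O[Si](C)(C)C(C)(C)C)c2C(O)CCOc2c1 | intermediate
8 | racemic 5-(tert-butyldimethylsilyloxy)-7-methoxychroman-4-yl methanesulfonate (not isolated) | COc1cc(O[Si](C)(C)C(C)(C)C)c2C(OS(C)(=O)=O)CCOc2c1 | intermediate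
9 | 5-(tert-butyldimethylsilyloxy)-7-methoxy-2H-chromene | COc1cc(O[Si](C)(C)C(C)(C)C)c2C=CCOc2c1 | intermediate
10 | 4-bromo-3-methoxyphenol | COc1cc(O)ccc1Br | starting material
11 | 3-chloro-3-methylbut-1-yne | CC(C)(Cl)C#C | starting material
12 | 1-bromo-2-methoxy-4-[(2-methylbut-3-yn-2-yl)oxy]benzene | COc1cc(OC(C)(C)C#C)ccc1Br | intermediate
13 | 4-bromo-5-methoxy-2-(3-methylbuta-1,2-dien-1-yl)phenol (not isolated) | COc1cc(O)c(C=C=C(C)C)cc1Br | intermediate
14 | 4-bromo-3-methoxy-6-(3-methylbut-2-en-1-ylidene)cyclohexa-2,4-dien-1-one (not isolated) | O=C1C=C(OC)C(Br)=CC1=CC=C(C)C | intermediate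
15 | 6-bromo-7-methoxy-2,2-dimethyl-2H-chromene | COc1cc2OC(C)(C)C=Cc2cc1Br | intermediate
16 | (7-methoxy-2,2-dimethyl-2H-chromen-6-yl)lithium (not isolated) | COc1cc2OC(C)(C)C=Cc2cc1[Li] | intermediate
17 | lithium trimethoxy(7-methoxy-2,2-dimethyl-2H-chromen-6-yl)borate (not isolated) | [Li+].COc1cc2OC(C)(C)C=Cc2cc1[B-](OC)(OC)OC | intermediate
18 | (7-methoxy-2,2-dimethyl-2H-chromen-6-yl)boronic acid | COc1cc2c(cc1B(O)O)C=CC(C)(C)O2 | intermediate
19 | (3S,4R)-trans-5-(tert-butyldimethylsilyloxy)-7-methoxy-3-(7-methoxy-2,2-dimethyl-2H-chromen-6-yl)chroman-4-ol | COc1cc(O[Si](C)(C)C(C)(C)C)c2c(c1)OC[C@H](c1cc3c(cc1OC)OC(C)(C)C=C3)[C@H]2O | intermediate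
20 | (3S)-5-(tert-butyldimethylsilyloxy)-7-methoxy-3-(7-methoxy-2,2-dimethyl-2H-chromen-6-yl)chroman-4-one | COc1cc(O[Si](C)(C)C(C)(C)C)c2c(c1)OC[C@H](c1cc3c(cc1OC)OC(C)(C)C=C3)C2=O | intermediate
21 | (3S)-5-hydroxy-7-methoxy-3-(7-methoxy-2,2-dimethyl-2H-chromen-6-yl)chroman-4-one | COc1cc(O)c2c(c1)OC[C@H](c1cc3c(cc1OC)OC(C)(C)C=C3)C2=O | target

**Totals**

Total step count: 12. Longest linear sequence: 9 steps (steps 1–6, then 10–12); the ring B branch is 3 steps (7–9).

**Steps most likely to fail**

Step 10 (the proposed new method). Several things may go wrong:
- The insertion may proceed with poor facial selectivity, or with the aryl group delivered to C4 instead of C3.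
- Protodeboronation or oxidative homocoupling of 18 may outrun transmetalation.
- The C4 palladium intermediate or the product alcohol may ionise and lose the C3 hydrogen, which would erase the stereocentre.
- Hydroquinone may compete with water for C4.

The fallback uses known chemistry, sets out from ketone 6 and bromide 15, and returns to the route at 20. Palladium-catalysed α-arylation of ketone 6 with bromide 15 (Pd2(dba)3, Xantphos, K3PO4, toluene, 80 °C) should give racemic 5-(tert-butyldimethylsilyloxy)-7-methoxy-3-(7-methoxy-2,2-dimethyl-2H-chromen-6-yl)chroman-4-one F1. Asymmetric transfer hydrogenation with dynamic kinetic resolution follows (RuCl[(S,S)-TsDPEN](p-cymene), HCO2H/Et3N, EtOAc, rt). In it C3 epimerises through the enol faster than the ketone is reduced, and the (S,S)-catalyst, which delivers (S)-carbinols from aryl ketones, reduces one enantiomer to the cis product. This should give (3S,4S)-cis-5-(tert-butyldimethylsilyloxy)-7-methoxy-3-(7-methoxy-2,2-dimethyl-2H-chromen-6-yl)chroman-4-ol F2. Dess–Martin oxidation of this alcohol under the conditions of step 11 rejoins the route at 20.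

Step 6. The mesylate may ionise to the donor-stabilised C4 cation faster than a proton is lost, so that the cation is captured by the product chromene (dimerisation) or by chloride; adventitious acid may also strip the silyl group. The fallback sets out from ketone 6 and returns at 9 without ever forming a benzylic alcohol. Enolisation with KN(SiMe3)2 and trapping with PhNTf2 in THF at −78 °C should give 5-(tert-butyldimethylsilyloxy)-7-methoxy-2H-chromen-4-yl trifluoromethanesulfonate F3. Palladium-catalysed transfer hydrogenolysis of this enol triflate (Pd(OAc)2, PPh3, HCO2H, n-Bu3N, DMF, 60 °C) then gives chromene 9.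

Step 8. The sigmatropic shift may go partly to the ortho carbon between the two oxygen substituents, giving the angular 5-methoxy isomer, and prolonged heating may degrade the chromene. The fallback sets out from phenol 10 and returns at 15. Friedel–Crafts acylation and oxa-Michael closure with 3-methylbut-2-enoic acid in P2O5/MeSO3H at 70 °C, where acylation is directed para to the methoxy group, should give 6-bromo-7-methoxy-2,2-dimethylchroman-4-one F4. Reduction with NaBH4 in MeOH gives racemic 6-bromo-7-methoxy-2,2-dimethylchroman-4-ol F5, and dehydration with catalytic p-TsOH in toluene at 80 °C rejoins the route at 15.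

**Further compounds**

F1 | step 10 | racemic 5-(tert-butyldimethylsilyloxy)-7-methoxy-3-(7-methoxy-2,2-dimethyl-2H-chromen-6-yl)chroman-4-one | COc1cc(O[Si](C)(C)C(C)(C)C)c2c(c1)OCC(c1cc3c(cc1OC)OC(C)(C)C=C3)C2=O
F2 | step 10 | (3S,4S)-cis-5-(tert-butyldimethylsilyloxy)-7-methoxy-3-(7-methoxy-2,2-dimethyl-2H-chromen-6-yl)chroman-4-ol | COc1cc(O[Si](C)(C)C(C)(C)C)c2c(c1)OC[C@H](c1cc3c(cc1OC)OC(C)(C)C=C3)[C@@H]2O
F3 | step 6 | 5-(tert-butyldimethylsilyloxy)-7-methoxy-2H-chromen-4-yl trifluoromethanesulfonate | COc1cc(O[Si](C)(C)C(C)(C)C)c2C(OS(=O)(=O)C(F)(F)F)=CCOc2c1
F4 | step 8 | 6-bromo-7-methoxy-2,2-dimethylchroman-4-one | COc1cc2OC(C)(C)CC(=O)c2cc1Br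
F5 | step 8 | racemic 6-bromo-7-methoxy-2,2-dimethylchroman-4-ol | COc1cc2OC(C)(C)CC(O)c2cc1Br
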